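**Strategy.** Everything rests on the C3–C4 ethano bridge of the oxepine ring (O1, quaternary C2, alkene C5=C6, C7), which separates the ring alkene carbon C5 from the oxygen-bearing C2. Phenyl vinyl sulfone stands in for this CH2–CH2 unit: in one flask a vinyl Grignard reagent (the later C5) adds to its β-carbon, and the α-sulfonyl carbanion so formed (C3) acylates dimethyl oxalate (the later C2 and carboxyl group). The precursors are thus three small pieces, and the product is desulfonylated to an α-keto ester. A copper–bis(oxazoline) Mukaiyama aldol then sets C2, the tertiary hydroxyl is allylated, and ring-closing metathesis at C5=C6 closes the ring.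

Key step: step 5

Remark on the chemistry: the (R,R) ligand in step 9 is chosen on the square-planar chelate model of copper–bis(oxazoline) complexes with α-keto esters, in which the (S,S) ligand exposes the si face of the ketone; the sense of induction is assumed to carry over to this keto ester and enol silane.

Step 1
Reactants: 1 5-bromo-2-methylpent-2-ene
Product: 2 (2E)-5-bromo-2-methylpent-2-en-1-ol
Conditions: SeO2 (0.1 equiv), t-BuOOH (2 equiv), CH2Cl2, 0 °C → rt
Reagents that add atoms: selenium dioxide (catalytic oxygen carrier), O=[Se]=O; tert-butyl hydroperoxide, CC(C)(C)OO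
Why: Riley allylic oxidation (ene reaction, then [2,3]-sigmatropic shift of the allylseleninic acid) should hydroxylate only the methyl group trans to the chain, which fixes the E geometry of the side-chain alkene of the target.

Step 2
Reactants: 2 (2E)-5-bromo-2-methylpent-2-en-1-ol
Product: 3 {[(2E)-5-bromo-2-methylpent-2-en-1-yl]oxy}(tert-butyl)diphenylsilane
Conditions: TBDPSCl, imidazole, CH2Cl2, rt
Reagents that add atoms: tert-butyl(chloro)diphenylsilane (TBDPSCl), CC(C)(C)[Si](Cl)(c1ccccc1)c1ccccc1
Why: Silyl ether formation at the primary alcohol should be clean, and the bulky silyl ether should survive the organomagnesium, acid and metathesis steps that follow.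

Step 3
Reactants: 3 {[(2E)-5-bromo-2-methylpent-2-en-1-yl]oxy}(tert-butyl)diphenylsilane; 4 prop-2-yn-1-ol
Product: 7 (5E)-7-(tert-butyldiphenylsilyloxy)-6-methyl-2-methylidenehept-5-en-1-ol, via homoallylic Grignard reagent 5 (not isolated), via alkenylmagnesium chelate 6 (not isolated)
Conditions: Mg, THF, 40 °C; 4 + MeMgBr (1.0 equiv), THF, 0 °C; then 5, CuBr·SMe2 (10 mol %), −20 °C → rt; aq. NH4Cl
Reagents that add atoms: none
Why: Copper-catalysed carbomagnesiation of the propargylic magnesium alkoxide should deliver the alkyl group to the internal alkyne carbon through the five-membered alkoxide chelate, so that protonation gives the 2-substituted allyl alcohol as one regioisomer.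

Step 4
Reactants: 7 (5E)-7-(tert-butyldiphenylsilyloxy)-6-methyl-2-methylidenehept-5-en-1-ol
Product: 8 (5E)-7-(tert-butyldiphenylsilyloxy)-6-methyl-2-methylidenehept-5-en-1-yl 2,2,2-trichloroethanimidate
Conditions: Cl3CCN, DBU (10 mol %), CH2Cl2, 0 °C
Reagents that add atoms: trichloroacetonitrile, N#CC(Cl)(Cl)Cl
Why: Base-catalysed addition of the alcohol to the nitrile (imidate formation) should give an allyl donor that can be activated by acid, without touching either alkene.

Step 5
Reactants: 9 vinylmagnesium bromide; 10 phenyl vinyl sulfone; 11 dimethyl oxalate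
Product: 13 methyl 3-(benzenesulfonyl)-2-oxohex-5-enoate, via magnesium sulfonyl carbanion 12 (not isolated)
Conditions: 9 (1.2 equiv), CuBr·SMe2 (10 mol %), THF, −78 °C, slow addition of 10; then cannulation into 11 (3 equiv), THF, −78 → −40 °C; aq. NH4Cl
Reagents that add atoms: none
Why: Copper-catalysed conjugate addition of the vinyl Grignard reagent to the β-carbon of the vinyl sulfone should join the vinyl CH (later C5) to the sulfone β-carbon (later C4) and leave an α-sulfonyl magnesium carbanion, which is then added to excess dimethyl oxalate at low temperature, where the chelated tetrahedral adduct should persist until the quench, so that the sulfone α-carbon (later C3) is joined once only to an oxalate carbonyl carbon (later C2). The closest known reaction type is the tandem conjugate addition–electrophile trapping of vinyl sulfones, combined with the mono-acylation of organomagnesium reagents by dialkyl oxalates. No ring is closed in this step; the oxepine is closed later at C5=C6 by metathesis. The only new stereocenter is the sulfonyl-bearing C3, which forms without control and is erased in step 6, so no stereocontrol is needed here. The step needs 1,4-addition instead of deprotonation of the vinylic sulfone hydrogen, which the soft organocopper intermediate should secure, and it needs the carbanion to meet the oxalate and not a second molecule of sulfone or the acidic product, which the slow addition of the sulfone and the inverse addition into excess oxalate should secure.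

Step 6
Reactants: 13 methyl 3-(benzenesulfonyl)-2-oxohex-5-enoate
Product: 14 methyl 2-oxohex-5-enoate
Conditions: Bu3SnH, AIBN (cat.), toluene, 80 °C
Reagents that add atoms: none
Why: Radical-chain desulfonylation of a β-keto sulfone (stannyl radical addition to the ketone oxygen, β-scission of the C–S bond, protonation of the tin enolate on work-up) should remove the activating group and leave the terminal alkene and the keto ester intact.

Step 7
Reactants: 15 1-(2,5-dihydroxyphenyl)ethan-1-one
Product: 16 1-[2,5-bis(tert-butyldimethylsilyloxy)phenyl]ethan-1-one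
Conditions: TBSCl, imidazole, DMF, rt
Reagents that add atoms: tert-butyl(chloro)dimethylsilane (TBSCl), CC(C)(C)[Si](C)(C)Cl
Why: Silyl ether formation at both phenols should mask the hydroquinone so that it cannot quench the Lewis acids and silyl triflate used later.

Step 8
Reactants: 16 1-[2,5-bis(tert-butyldimethylsilyloxy)phenyl]ethan-1-one
Product: 17 {1-[2,5-bis(tert-butyldimethylsilyloxy)phenyl]ethenyloxy}trimethylsilane
Conditions: TMSOTf, Et3N, CH2Cl2, 0 °C
Reagents that add atoms: trimethylsilyl trifluoromethanesulfonate (TMSOTf), C[Si](C)(C)OS(=O)(=O)C(F)(F)F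
Why: Soft enolisation of the methyl ketone by a silyl triflate and an amine base (silyl enol ether formation) should give the only possible enol silane.

Step 9
Reactants: 14 methyl 2-oxohex-5-enoate; 17 {1-[2,5-bis(tert-butyldimethylsilyloxy)phenyl]ethenyloxy}trimethylsilane
Product: 19 methyl (2R)-2-{2-[2,5-bis(tert-butyldimethylsilyloxy)phenyl]-2-oxoethyl}-2-hydroxyhex-5-enoate, via trimethylsilyl ether 18 (not isolated)
Conditions: [Cu((R,R)-t-Bu-box)](OTf)2 (10 mol %), THF, −78 °C; then 1 M HCl, THF, rt
Reagents that add atoms: none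
Why: In this catalytic enantioselective Mukaiyama aldol addition the keto ester should chelate the square-planar divalent copper centre through both carbonyl oxygens, and the tert-butyl groups of the (R,R) ligand should leave only the re face of the ketone open, so that the quaternary carbinol center C2 forms with the (R) configuration.

Step 10
Reactants: 19 methyl (2R)-2-{2-[2,5-bis(tert-butyldimethylsilyloxy)phenyl]-2-oxoethyl}-2-hydroxyhex-5-enoate; 8 (5E)-7-(tert-butyldiphenylsilyloxy)-6-methyl-2-methylidenehept-5-en-1-yl 2,2,2-trichloroethanimidate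
Product: 20 methyl (2R)-2-{2-[2,5-bis(tert-butyldimethylsilyloxy)phenyl]-2-oxoethyl}-2-{[(5E)-7-(tert-butyldiphenylsilyloxy)-6-methyl-2-methylidenehept-5-en-1-yl]oxy}hex-5-enoate
Conditions: TMSOTf (10 mol %), CH2Cl2/cyclohexane, 0 °C
Reagents that add atoms: none
Why: Acid-catalysed O-alkylation by an allyl trichloroacetimidate (imidate etherification) should alkylate the hindered tertiary hydroxyl without base, which avoids the retro-aldol cleavage that an alkoxide of this β-hydroxy ketone would suffer, and the stereocenter is not involved.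

Step 11
Reactants: 20 methyl (2R)-2-{2-[2,5-bis(tert-butyldimethylsilyloxy)phenyl]-2-oxoethyl}-2-{[(5E)-7-(tert-butyldiphenylsilyloxy)-6-methyl-2-methylidenehept-5-en-1-yl]oxy}hex-5-enoate
Product: 21 methyl (2R)-2-{2-[2,5-bis(tert-butyldimethylsilyloxy)phenyl]-2-oxoethyl}-6-[(3E)-5-(tert-butyldiphenylsilyloxy)-4-methylpent-3-en-1-yl]-2,3,4,7-tetrahydrooxepine-2-carboxylate
Conditions: second-generation Grubbs catalyst RuCl2(=CHPh)(PCy3)(H2IMes) (5 mol %), CH2Cl2, 40 °C, 5 mM
Reagents that add atoms: none
Why: Ring-closing metathesis between the monosubstituted and the 1,1-disubstituted alkene should close the seven-membered oxepine ring and form the trisubstituted C5=C6 alkene, whose geometry the ring enforces, while the trisubstituted side-chain alkene is too hindered to compete.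

Step 12
Reactants: 21 methyl (2R)-2-{2-[2,5-bis(tert-butyldimethylsilyloxy)phenyl]-2-oxoethyl}-6-[(3E)-5-(tert-butyldiphenylsilyloxy)-4-methylpent-3-en-1-yl]-2,3,4,7-tetrahydrooxepine-2-carboxylate
Product: 22 (2R)-2-{2-[2,5-bis(tert-butyldimethylsilyloxy)phenyl]-2-oxoethyl}-6-[(3E)-5-(tert-butyldiphenylsilyloxy)-4-methylpent-3-en-1-yl]-2,3,4,7-tetrahydrooxepine-2-carboxylic acid
Conditions: Me3SnOH, ClCH2CH2Cl, 70 °C; then 0.1 M aq. HCl
Reagents that add atoms: trimethyltin hydroxide, C[Sn](C)(C)O
Why: Trimethyltin hydroxide cleaves methyl esters by acyl substitution under nearly neutral conditions (mild ester hydrolysis), which should spare the β-alkoxy ketone from E1cB ring opening and leave C2 untouched.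

Step 13
Reactants: 22 (2R)-2-{2-[2,5-bis(tert-butyldimethylsilyloxy)phenyl]-2-oxoethyl}-6-[(3E)-5-(tert-butyldiphenylsilyloxy)-4-methylpent-3-en-1-yl]-2,3,4,7-tetrahydrooxepine-2-carboxylic acid
Product: 23 (2R)-2-[2-(2,5-dihydroxyphenyl)-2-oxoethyl]-6-[(3E)-5-hydroxy-4-methylpent-3-en-1-yl]-2,3,4,7-tetrahydrooxepine-2-carboxylic acid
Conditions: HF·pyridine, pyridine, THF, 0 °C → rt
Reagents that add atoms: none
Why: Fluoride-driven silyl ether cleavage under buffered, non-basic conditions should free both phenols and the allylic alcohol without harming the oxepine or the base-labile β-alkoxy ketone.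

**Compound list**

1 | 5-bromo-2-methylpent-2-ene | CC(C)=CCCBr | starting material
2 | (2E)-5-bromo-2-methylpent-2-en-1-ol | C/C(=C\CCBr)CO | intermediate
3 | {[(2E)-5-bromo-2-methylpent-2-en-1-yl]oxy}(tert-butyl)diphenylsilane | C/C(=C\CCBr)CO[Si](c1ccccc1)(c1ccccc1)C(C)(C)C | intermediate
4 | prop-2-yn-1-ol | C#CCO | starting material
5 | bromo{(3E)-5-(tert-butyldiphenylsilyloxy)-4-methylpent-3-en-1-yl}magnesium (homoallylic Grignard reagent) | C/C(=C\CC[Mg]Br)CO[Si](c1ccccc1)(c1ccccc1)C(C)(C)C | intermediate
6 | bromo{(1Z,5E)-2-[(bromomagnesiooxy)methyl]-7-(tert-butyldiphenylsilyloxy)-6-methylhepta-1,5-dien-1-yl}magnesium (alkenylmagnesium chelate, Mg cis to CH2O) | C/C(=C\CC/C(=C/[Mg]Br)CO[Mg]Br)CO[Si](c1ccccc1)(c1ccccc1)C(C)(C)C | intermediate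
7 | (5E)-7-(tert-butyldiphenylsilyloxy)-6-methyl-2-methylidenehept-5-en-1-ol | C/C(=C\CCC(=C)CO)CO[Si](c1ccccc1)(c1ccccc1)C(C)(C)C | intermediate
8 | (5E)-7-(tert-butyldiphenylsilyloxy)-6-methyl-2-methylidenehept-5-en-1-yl 2,2,2-trichloroethanimidate | C/C(=C\CCC(=C)COC(=N)C(Cl)(Cl)Cl)CO[Si](c1ccccc1)(c1ccccc1)C(C)(C)C | intermediate
9 | vinylmagnesium bromide (bromo(ethenyl)magnesium) | C=C[Mg]Br | starting material
10 | phenyl vinyl sulfone ((ethenesulfonyl)benzene) | C=CS(=O)(=O)c1ccccc1 | starting material
11 | dimethyl oxalate | COC(=O)C(=O)OC | starting material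
12 | [1-(benzenesulfonyl)but-3-en-1-yl]magnesium bromide (magnesium sulfonyl carbanion) | C=CCC([Mg]Br)S(=O)(=O)c1ccccc1 | intermediate
13 | methyl 3-(benzenesulfonyl)-2-oxohex-5-enoate (racemic at C3) | C=CCC(C(=O)C(=O)OC)S(=O)(=O)c1ccccc1 | intermediate
14 | methyl 2-oxohex-5-enoate | C=CCCC(=O)C(=O)OC | intermediate
15 | 1-(2,5-dihydroxyphenyl)ethan-1-one | CC(=O)c1cc(O)ccc1O | starting material
16 | 1-[2,5-bis(tert-butyldimethylsilyloxy)phenyl]ethan-1-one | CC(=O)c1cc(O[Si](C)(C)C(C)(C)C)ccc1O[Si](C)(C)C(C)(C)C | intermediate
17 | {1-[2,5-bis(tert-butyldimethylsilyloxy)phenyl]ethenyloxy}trimethylsilane | C=C(O[Si](C)(C)C)c1cc(O[Si](C)(C)C(C)(C)C)ccc1O[Si](C)(C)C(C)(C)C | intermediate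
18 | methyl (2R)-2-{2-[2,5-bis(tert-butyldimethylsilyloxy)phenyl]-2-oxoethyl}-2-(trimethylsilyloxy)hex-5-enoate | C=CCC[C@@](CC(=O)c1cc(O[Si](C)(C)C(C)(C)C)ccc1O[Si](C)(C)C(C)(C)C)(C(=O)OC)O[Si](C)(C)C | intermediate
19 | methyl (2R)-2-{2-[2,5-bis(tert-butyldimethylsilyloxy)phenyl]-2-oxoethyl}-2-hydroxyhex-5-enoate | C=CCC[C@@](CC(=O)c1cc(O[Si](C)(C)C(C)(C)C)ccc1O[Si](C)(C)C(C)(C)C)(C(=O)OC)O | intermediate
20 | methyl (2R)-2-{2-[2,5-bis(tert-butyldimethylsilyloxy)phenyl]-2-oxoethyl}-2-{[(5E)-7-(tert-butyldiphenylsilyloxy)-6-methyl-2-methylidenehept-5-en-1-yl]oxy}hex-5-enoate | C=CCC[C@@](CC(=O)c1cc(O[Si](C)(C)C(C)(C)C)ccc1O[Si](C)(C)C(C)(C)C)(C(=O)OC)OCC(=C)CC/C=C(\C)CO[Si](c1ccccc1)(c1ccccc1)C(C)(C)C | intermediate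
21 | methyl (2R)-2-{2-[2,5-bis(tert-butyldimethylsilyloxy)phenyl]-2-oxoethyl}-6-[(3E)-5-(tert-butyldiphenylsilyloxy)-4-methylpent-3-en-1-yl]-2,3,4,7-tetrahydrooxepine-2-carboxylate | C/C(=C\CCC1=CCC[C@@](CC(=O)c2cc(O[Si](C)(C)C(C)(C)C)ccc2O[Si](C)(C)C(C)(C)C)(C(=O)OC)OC1)CO[Si](c1ccccc1)(c1ccccc1)C(C)(C)C | intermediate
22 | (2R)-2-{2-[2,5-bis(tert-butyldimethylsilyloxy)phenyl]-2-oxoethyl}-6-[(3E)-5-(tert-butyldiphenylsilyloxy)-4-methylpent-3-en-1-yl]-2,3,4,7-tetrahydrooxepine-2-carboxylic acid | C/C(=C\CCC1=CCC[C@@](CC(=O)c2cc(O[Si](C)(C)C(C)(C)C)ccc2O[Si](C)(C)C(C)(C)C)(C(=O)O)OC1)CO[Si](c1ccccc1)(c1ccccc1)C(C)(C)C | intermediate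
23 | (2R)-2-[2-(2,5-dihydroxyphenyl)-2-oxoethyl]-6-[(3E)-5-hydroxy-4-methylpent-3-en-1-yl]-2,3,4,7-tetrahydrooxepine-2-carboxylic acid | C/C(=C\CCC1=CCC[C@@](CC(=O)c2cc(O)ccc2O)(C(=O)O)OC1)CO | target

**Step count.** Total: 13 steps. Longest linear sequence: 8 steps (1 → 2 → 3 → 7 → 8 → 20 → 21 → 22 → 23).

**Steps most likely to fail**

1. Step 10. What may go wrong: the hindered, hydrogen-bonded tertiary hydroxyl is a poor nucleophile, so the activated imidate may be consumed by ionisation, cation–alkene cyclisation or rearrangement to the amide before it etherifies, and the acid may dehydrate the aldol. Fallback (silver-assisted alkylation by a halide in place of acid-catalysed imidate transfer): it sets out from 7 and 19 and comes back at 20. Alcohol 7 is converted by CBr4 and PPh3 (CH2Cl2, 0 °C, Appel reaction) into the allylic bromide tert-butyl{[(2E)-7-bromo-2-methyl-6-methylidenehept-2-en-1-yl]oxy}diphenylsilane F1. Alcohol 19 is then alkylated by F1 with AgOTf and 2,6-di-tert-butyl-4-methylpyridine (CH2Cl2, 0 °C, dark), where halide abstraction by silver should drive O-alkylation under buffered conditions and give 20.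

2. Step 5. What may go wrong: anionic oligomerisation (the sulfonyl carbanion adding to a second molecule of vinyl sulfone), and loss of the carbanion by proton transfer from the acidic keto sulfone or by double acylation of the oxalate. Fallback (the two bond formations are separated, so that the carbanion is generated alone and with defined stoichiometry): it sets out from 9 and 10 and comes back at 13. Reagent 9 is added to 10 (CuBr·SMe2 cat., THF, −78 °C) and the mixture is quenched with aq. NH4Cl to give isolated (but-3-en-1-ylsulfonyl)benzene F2. F2 is deprotonated by n-BuLi (THF, −78 °C) and the lithium carbanion is added to excess 11 at −78 °C to give 13.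

3. Step 12. What may go wrong: retro-oxa-Michael (E1cB) opening of the oxepine at the C2–O bond once the hydroxide reagent enolises the aryl ketone, and slow acyl substitution at the hindered ester. Fallback (alkyl–oxygen cleavage in place of acyl–oxygen cleavage): it sets out from 21 and comes back at 22. LiI in refluxing ethyl acetate should remove the methyl group by SN2 attack of iodide on the O-methyl carbon, which is insensitive to the hindrance at C2 and needs no hydroxide; acidic work-up gives 22. This fallback makes no new compound (F0).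

**Further compounds**

F1 | step 10 | tert-butyl{[(2E)-7-bromo-2-methyl-6-methylidenehept-2-en-1-yl]oxy}diphenylsilane | C/C(=C\CCC(=C)CBr)CO[Si](c1ccccc1)(c1ccccc1)C(C)(C)C
F2 | step 5 | (but-3-en-1-ylsulfonyl)benzene | C=CCCS(=O)(=O)c1ccccc1
F0 | step 12 | none | none
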